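**Retrosynthetic overview**

1. Numbering: ring A is C1–C5 with C10, ring B is C5–C10, C11 is the methylene carbon on C4, C15 is the benzylic carbon on C9, and the arene is C1' (on C15), C2' (OH), C3' (OMe), C5' (CO2Me).
2. Feature: C9 is a quaternary ring B carbon carrying a methyl and C15, next to C8, whose methyl can be carried as an exocyclic alkenyl carbon. An alkenylpalladium at C8 that inserts a C9=C15 alkene therefore closes ring B and leaves palladium on C15 with no β-hydrogen, free to be arylated.
3. Late disconnections: C4=C11 (methylenation of a C4 ketone) and the C8 methyl (hydrogenation of an 8-methylene group).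
4. Key disconnection: C8–C9 and C15–C1' together, by a domino Heck–Suzuki reaction of a ring A enol triflate with an aryl pinacol boronate. The triflate comes from 2-methylcyclohex-2-enone (conjugate isopropenylation sets C10, Mukaiyama–Michael addition sets C5); the boronate comes from methyl vanillate.
5. Ring order: ring A is bought, ring B is closed in the key step, and the arene is attached in the same operation.

Key step: step 11

Remark: the C4 oxygen is carried as the 4β (equatorial) silyl ether, the epimer that hydride attack anti to the C5 methyl should give; C4 is a spectator centre erased in step 14. The two ketones of the Michael adduct are told apart by selective acetalisation before reduction. Palladium intermediates are written without their phosphine ligands.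

**Route**

Step 1
Reactants: 1 2-methylcyclohex-2-en-1-one; 2 isopropenylmagnesium bromide
Product: 4 (S)-trimethyl{[2-methyl-3-(prop-1-en-2-yl)cyclohex-1-en-1-yl]oxy}silane, via bromomagnesium enolate 3 (not isolated)
Conditions: CuBr·SMe2 (5 mol %), (R)-1-[(S)-2-(diphenylphosphino)ferrocenyl]ethyldicyclohexylphosphine or its enantiomer (6 mol %; the antipode that gives 10S), t-BuOMe, −75 °C; then TMSCl, Et3N, DMPU, −75 °C to rt
Reagents that add atoms: chlorotrimethylsilane, C[Si](C)(C)Cl
Why: Copper-catalysed asymmetric conjugate addition of a Grignard reagent to an α-substituted cyclic enone, in which the chiral copper–diphosphine complex selects the enone face and sets C10 as S, followed by O-silylation of the regiodefined magnesium enolate 3, which stores the C4–C5 enolate for the next step.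

Step 2
Reactants: 4 (S)-trimethyl{[2-methyl-3-(prop-1-en-2-yl)cyclohex-1-en-1-yl]oxy}silane; 5 methyl vinyl ketone
Product: 6 (2S,3S)-2-methyl-2-(3-oxobutyl)-3-(prop-1-en-2-yl)cyclohexan-1-one
Conditions: BF3·OEt2, i-PrOH, CH2Cl2, −78 °C
Reagents that add atoms: none
Why: Mukaiyama–Michael addition in which the BF3-activated enone is attacked by the C5 terminus of the enol ether on the face anti to the neighbouring isopropenyl group (held pseudo-axial by allylic strain with the C5 methyl), which sets the quaternary C5 as S with the oxobutyl chain trans to the isopropenyl group, while isopropanol protonates the product enolate and takes up the silyl group.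

Step 3
Reactants: 6 (2S,3S)-2-methyl-2-(3-oxobutyl)-3-(prop-1-en-2-yl)cyclohexan-1-one
Product: 7 (2S,3S)-2-methyl-2-[2-(2-methyl-1,3-dioxolan-2-yl)ethyl]-3-(prop-1-en-2-yl)cyclohexan-1-one
Conditions: (TMSOCH2)2, TMSOTf (2 mol %), CH2Cl2, −78 to −20 °C
Reagents that add atoms: 1,2-bis(trimethylsilyloxy)ethane, C[Si](C)(C)OCCO[Si](C)(C)C
Why: Noyori acetalisation under kinetic control should occur only at the unhindered methyl ketone, the ring ketone being shielded by the adjacent quaternary C5, so that the two carbonyl groups are told apart before any hydride or base is used.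

Step 4
Reactants: 7 (2S,3S)-2-methyl-2-[2-(2-methyl-1,3-dioxolan-2-yl)ethyl]-3-(prop-1-en-2-yl)cyclohexan-1-one
Product: 8 (1S,2S,3S)-2-methyl-2-[2-(2-methyl-1,3-dioxolan-2-yl)ethyl]-3-(prop-1-en-2-yl)cyclohexan-1-ol
Conditions: NaBH4, MeOH, 0 °C to rt
Reagents that add atoms: none
Why: Borohydride reduction of the ring ketone, in which hydride should approach C4 from the α face, anti to the C5 methyl and the C10 isopropenyl group, to give the 4β alcohol (C4 S, cis to the C5 methyl); this centre is erased in step 14.

Step 5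
Reactants: 8 (1S,2S,3S)-2-methyl-2-[2-(2-methyl-1,3-dioxolan-2-yl)ethyl]-3-(prop-1-en-2-yl)cyclohexan-1-ol
Product: 9 tert-butyldimethyl{[(1S,2S,3S)-2-methyl-2-[2-(2-methyl-1,3-dioxolan-2-yl)ethyl]-3-(prop-1-en-2-yl)cyclohexyl]oxy}silane
Conditions: TBSOTf, 2,6-lutidine, CH2Cl2, 0 °C
Reagents that add atoms: tert-butyldimethylsilyl trifluoromethanesulfonate, CC(C)(C)[Si](C)(C)OS(=O)(=O)C(F)(F)F
Why: Silylation of the hindered secondary alcohol with a silyl triflate and a non-nucleophilic base gives an ether that is inert to base, palladium and hydrogenation and, unlike a C4 methylene group, offers no competing alkene to the carbopalladation.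

Step 6
Reactants: 9 tert-butyldimethyl{[(1S,2S,3S)-2-methyl-2-[2-(2-methyl-1,3-dioxolan-2-yl)ethyl]-3-(prop-1-en-2-yl)cyclohexyl]oxy}silane
Product: 10 4-[(1S,2S,6S)-2-(tert-butyldimethylsilyloxy)-1-methyl-6-(prop-1-en-2-yl)cyclohexyl]butan-2-one
Conditions: PPTS, acetone/H2O, 60 °C
Reagents that add atoms: water, O
Why: Mild acid-catalysed acetal hydrolysis releases the methyl ketone while the hindered secondary silyl ether and the isopropenyl group should be untouched.

Step 7
Reactants: 10 4-[(1S,2S,6S)-2-(tert-butyldimethylsilyloxy)-1-methyl-6-(prop-1-en-2-yl)cyclohexyl]butan-2-one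
Product: 12 4-[(1S,2S,6S)-2-(tert-butyldimethylsilyloxy)-1-methyl-6-(prop-1-en-2-yl)cyclohexyl]but-1-en-2-yl trifluoromethanesulfonate, via potassium enolate 11 (not isolated)
Conditions: KN(SiMe3)2, THF, −78 °C; then PhNTf2, −78 to 0 °C
Reagents that add atoms: N-phenylbis(trifluoromethanesulfonimide), O=S(=O)(N(c1ccccc1)S(=O)(=O)C(F)(F)F)C(F)(F)F
Why: Kinetic deprotonation of the methyl ketone at its methyl group by the bulky amide base at −78 °C gives the terminal enolate 11, and O-sulfonylation with N-phenyltriflimide gives the 2-triflyloxy-1-alkene.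

Step 8
Reactants: 13 methyl vanillate
Product: 14 methyl 3-bromo-4-hydroxy-5-methoxybenzoate
Conditions: Br2, AcOH, rt
Reagents that add atoms: bromine, BrBr
Why: Electrophilic aromatic bromination goes ortho to the phenol (the para position is blocked by the ester), which marks the future C1'.

Step 9
Reactants: 14 methyl 3-bromo-4-hydroxy-5-methoxybenzoate
Product: 15 methyl 3-bromo-5-methoxy-4-(methoxymethoxy)benzoate
Conditions: MOMCl, i-Pr2NEt, CH2Cl2, 0 °C to rt
Reagents that add atoms: chloromethyl methyl ether, COCCl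
Why: O-Alkylation of the phenol (methoxymethyl protection) removes the acidic O–H that would interfere with borylation, cross-coupling and the later oxidation.

Step 10
Reactants: 15 methyl 3-bromo-5-methoxy-4-(methoxymethoxy)benzoate
Product: 16 methyl 3-methoxy-4-(methoxymethoxy)-5-(4,4,5,5-tetramethyl-1,3,2-dioxaborolan-2-yl)benzoate
Conditions: B2pin2, Pd(dppf)Cl2 (5 mol %), KOAc, 1,4-dioxane, 90 °C
Reagents that add atoms: bis(pinacolato)diboron, CC1(C)OB(OC1(C)C)B1OC(C)(C)C(C)(C)O1
Why: Miyaura borylation of the aryl bromide, with KOAc as a base too weak to let the product boronate couple with remaining bromide.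

Step 11
Reactants: 12 4-[(1S,2S,6S)-2-(tert-butyldimethylsilyloxy)-1-methyl-6-(prop-1-en-2-yl)cyclohexyl]but-1-en-2-yl trifluoromethanesulfonate; 16 methyl 3-methoxy-4-(methoxymethoxy)-5-(4,4,5,5-tetramethyl-1,3,2-dioxaborolan-2-yl)benzoate
Product: 19 methyl 3-{[(1S,4aS,5S,8aS)-5-(tert-butyldimethylsilyloxy)-1,4a-dimethyl-2-methylidenedecahydronaphthalen-1-yl]methyl}-5-methoxy-4-(methoxymethoxy)benzoate (trans-decalin; 5-Me β, 9-Me β, 10-H α, C15 α, 4-OTBS β), via alkenylpalladium triflate 17 (not isolated), via neopentylpalladium triflate 18 (not isolated)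
Conditions: Pd(PPh3)4 (10 mol %), K3PO4, 1,4-dioxane/H2O (20:1), 80 °C, 16 added slowly
Reagents that add atoms: none
Why: Oxidative addition of zerovalent palladium into the C8–OTf bond gives alkenylpalladium 17, syn insertion of the C9=C15 alkene forms the C8–C9 bond and neopentylpalladium 18, which cannot undergo β-hydride elimination because C9 is quaternary, and transmetallation with the phosphate-activated boronate followed by reductive elimination forms the C15–C1' bond. The closest known reaction type is the domino intramolecular Heck–Suzuki (cyclisation–anion capture) reaction of alkenyl or aryl electrophiles that carry a 1,1-disubstituted alkene. Ring B closes in the 6-exo-trig mode through a chair-like transition state built on the ring A chair in which the C10–C9 and C5–C6 arms are trans-diequatorial (the only conformer in which they can meet, and the ground state because ring inversion would place the C4 silyl ether and the isopropenyl group 1,3-diaxial), so the ring fusion is trans. The new stereocentre C9 is controlled by the axial C5 methyl: the palladium-bearing alkene terminus C15 takes the outward pseudo-equatorial position and the small methyl the pseudo-axial position syn to the C5 methyl, because the other rotamer would press C15 and its palladium–phosphine unit into a 1,3-diaxial contact with that methyl. The step needs ring closure to outrun direct Suzuki coupling of 17, which the intramolecular cationic (triflate) insertion and a low boronate concentration should secure, and it needs arylation of 18 to outrun 3-exo attack on the C8 methylene, which is disfavoured because the equatorial C15–Pd bond lies near the nodal plane of that π bond.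

Step 12
Reactants: 19 methyl 3-{[(1S,4aS,5S,8aS)-5-(tert-butyldimethylsilyloxy)-1,4a-dimethyl-2-methylidenedecahydronaphthalen-1-yl]methyl}-5-methoxy-4-(methoxymethoxy)benzoate
Product: 20 methyl 3-{[(1R,2S,4aS,5S,8aS)-5-(tert-butyldimethylsilyloxy)-1,2,4a-trimethyldecahydronaphthalen-1-yl]methyl}-5-methoxy-4-(methoxymethoxy)benzoate
Conditions: H2 (1 atm), PtO2, EtOAc, rt
Reagents that add atoms: none
Why: Heterogeneous catalytic hydrogenation of the 1,1-disubstituted alkene, with hydrogen expected to reach C8 from the α face, away from the axial C9 methyl on the β face, so that the new methyl is β and equatorial (C8 S).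

Step 13
Reactants: 20 methyl 3-{[(1R,2S,4aS,5S,8aS)-5-(tert-butyldimethylsilyloxy)-1,2,4a-trimethyldecahydronaphthalen-1-yl]methyl}-5-methoxy-4-(methoxymethoxy)benzoate
Product: 21 methyl 3-{[(1R,2S,4aS,5S,8aS)-5-hydroxy-1,2,4a-trimethyldecahydronaphthalen-1-yl]methyl}-5-methoxy-4-(methoxymethoxy)benzoate
Conditions: HF·pyridine, THF, 0 °C to 40 °C
Reagents that add atoms: none
Why: Fluoride-induced cleavage of the silyl ether, driven by Si–F bond formation, under buffered conditions that the methoxymethyl ether and the methyl ester should survive.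

Step 14
Reactants: 21 methyl 3-{[(1R,2S,4aS,5S,8aS)-5-hydroxy-1,2,4a-trimethyldecahydronaphthalen-1-yl]methyl}-5-methoxy-4-(methoxymethoxy)benzoate
Product: 22 methyl 3-methoxy-4-(methoxymethoxy)-5-{[(1R,2S,4aS,8aS)-1,2,4a-trimethyl-5-oxodecahydronaphthalen-1-yl]methyl}benzoate
Conditions: Dess–Martin periodinane, CH2Cl2, rt
Reagents that add atoms: none
Why: Dess–Martin oxidation of the secondary alcohol to the ketone under near-neutral conditions; the α carbon C5 is quaternary, so no centre can epimerise.

Step 15
Reactants: 22 methyl 3-methoxy-4-(methoxymethoxy)-5-{[(1R,2S,4aS,8aS)-1,2,4a-trimethyl-5-oxodecahydronaphthalen-1-yl]methyl}benzoate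
Product: 23 methyl 3-methoxy-4-(methoxymethoxy)-5-{[(1R,2S,4aS,8aS)-1,2,4a-trimethyl-5-methylidenedecahydronaphthalen-1-yl]methyl}benzoate
Conditions: Zn, CH2Br2, TiCl4, THF/CH2Cl2, 0 °C to rt
Reagents that add atoms: dibromomethane, BrCBr
Why: Takai–Lombardo methylenation with the geminal dizinc reagent activated by TiCl4, which is non-basic, reacts with ketones but not with esters, and is small enough for the neopentyl C4 carbonyl.

Step 16
Reactants: 23 methyl 3-methoxy-4-(methoxymethoxy)-5-{[(1R,2S,4aS,8aS)-1,2,4a-trimethyl-5-methylidenedecahydronaphthalen-1-yl]methyl}benzoate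
Product: 24 polyfibrospongol A, methyl 4-hydroxy-3-methoxy-5-{[(1R,2S,4aS,8aS)-1,2,4a-trimethyl-5-methylidenedecahydronaphthalen-1-yl]methyl}benzoate
Conditions: HCl (0.2 M in MeOH), MeOH, 0 °C to rt
Reagents that add atoms: none
Why: Acid-catalysed acetal exchange with methanol removes the methoxymethyl group, and dilute acid at room temperature is chosen so that the C4=C11 alkene is not protonated.

**Compound list**

1 | 2-methylcyclohex-2-en-1-one | CC1=CCCCC1=O | starting material
2 | isopropenylmagnesium bromide | C=C(C)[Mg]Br | starting material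
3 | bromomagnesium (S)-2-methyl-3-(prop-1-en-2-yl)cyclohex-1-en-1-olate | C=C(C)[C@@H]1CCCC(O[Mg]Br)=C1C | intermediate
4 | (S)-trimethyl{[2-methyl-3-(prop-1-en-2-yl)cyclohex-1-en-1-yl]oxy}silane | C=C(C)[C@@H]1CCCC(O[Si](C)(C)C)=C1C | intermediate
5 | methyl vinyl ketone | CC(=O)C=C | starting material
6 | (2S,3S)-2-methyl-2-(3-oxobutyl)-3-(prop-1-en-2-yl)cyclohexan-1-one | C=C(C)[C@@H]1CCCC(=O)[C@@]1(C)CCC(C)=O | intermediate
7 | (2S,3S)-2-methyl-2-[2-(2-methyl-1,3-dioxolan-2-yl)ethyl]-3-(prop-1-en-2-yl)cyclohexan-1-one | C=C(C)[C@@H]1CCCC(=O)[C@@]1(C)CCC1(C)OCCO1 | intermediate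
8 | (1S,2S,3S)-2-methyl-2-[2-(2-methyl-1,3-dioxolan-2-yl)ethyl]-3-(prop-1-en-2-yl)cyclohexan-1-ol | C=C(C)[C@@H]1CCC[C@H](O)[C@@]1(C)CCC1(C)OCCO1 | intermediate
9 | tert-butyldimethyl{[(1S,2S,3S)-2-methyl-2-[2-(2-methyl-1,3-dioxolan-2-yl)ethyl]-3-(prop-1-en-2-yl)cyclohexyl]oxy}silane | C=C(C)[C@@H]1CCC[C@H](O[Si](C)(C)C(C)(C)C)[C@@]1(C)CCC1(C)OCCO1 | intermediate
10 | 4-[(1S,2S,6S)-2-(tert-butyldimethylsilyloxy)-1-methyl-6-(prop-1-en-2-yl)cyclohexyl]butan-2-one | C=C(C)[C@@H]1CCC[C@H](O[Si](C)(C)C(C)(C)C)[C@@]1(C)CCC(C)=O | intermediate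
11 | potassium 4-[(1S,2S,6S)-2-(tert-butyldimethylsilyloxy)-1-methyl-6-(prop-1-en-2-yl)cyclohexyl]but-1-en-2-olate | C=C(C)[C@@H]1CCC[C@H](O[Si](C)(C)C(C)(C)C)[C@@]1(C)CCC(=C)O[K] | intermediate
12 | 4-[(1S,2S,6S)-2-(tert-butyldimethylsilyloxy)-1-methyl-6-(prop-1-en-2-yl)cyclohexyl]but-1-en-2-yl trifluoromethanesulfonate | C=C(C)[C@@H]1CCC[C@H](O[Si](C)(C)C(C)(C)C)[C@@]1(C)CCC(=C)OS(=O)(=O)C(F)(F)F | intermediate
13 | methyl vanillate | COC(=O)c1ccc(O)c(OC)c1 | starting material
14 | methyl 3-bromo-4-hydroxy-5-methoxybenzoate | COC(=O)c1cc(Br)c(O)c(OC)c1 | intermediate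
15 | methyl 3-bromo-5-methoxy-4-(methoxymethoxy)benzoate | COCOc1c(Br)cc(C(=O)OC)cc1OC | intermediate
16 | methyl 3-methoxy-4-(methoxymethoxy)-5-(4,4,5,5-tetramethyl-1,3,2-dioxaborolan-2-yl)benzoate | COCOc1c(OC)cc(C(=O)OC)cc1B1OC(C)(C)C(C)(C)O1 | intermediate
17 | alkenylpalladium triflate from 12, palladium on C8 (phosphine ligands omitted) | C=C(C)[C@@H]1CCC[C@H](O[Si](C)(C)C(C)(C)C)[C@@]1(C)CCC(=C)[Pd]OS(=O)(=O)C(F)(F)F | intermediate
18 | neopentylpalladium triflate, ring B closed, palladium on C15 (phosphine ligands omitted) | C=C1CC[C@]2(C)[C@@H](O[Si](C)(C)C(C)(C)C)CCC[C@H]2[C@]1(C)C[Pd]OS(=O)(=O)C(F)(F)F | intermediate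
19 | methyl 3-{[(1S,4aS,5S,8aS)-5-(tert-butyldimethylsilyloxy)-1,4a-dimethyl-2-methylidenedecahydronaphthalen-1-yl]methyl}-5-methoxy-4-(methoxymethoxy)benzoate | C=C1CC[C@]2(C)[C@@H](O[Si](C)(C)C(C)(C)C)CCC[C@H]2[C@]1(C)Cc1cc(C(=O)OC)cc(OC)c1OCOC | intermediate
20 | methyl 3-{[(1R,2S,4aS,5S,8aS)-5-(tert-butyldimethylsilyloxy)-1,2,4a-trimethyldecahydronaphthalen-1-yl]methyl}-5-methoxy-4-(methoxymethoxy)benzoate | C[C@H]1CC[C@]2(C)[C@@H](O[Si](C)(C)C(C)(C)C)CCC[C@H]2[C@]1(C)Cc1cc(C(=O)OC)cc(OC)c1OCOC | intermediate
21 | methyl 3-{[(1R,2S,4aS,5S,8aS)-5-hydroxy-1,2,4a-trimethyldecahydronaphthalen-1-yl]methyl}-5-methoxy-4-(methoxymethoxy)benzoate | C[C@H]1CC[C@]2(C)[C@@H](O)CCC[C@H]2[C@]1(C)Cc1cc(C(=O)OC)cc(OC)c1OCOC | intermediate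
22 | methyl 3-methoxy-4-(methoxymethoxy)-5-{[(1R,2S,4aS,8aS)-1,2,4a-trimethyl-5-oxodecahydronaphthalen-1-yl]methyl}benzoate | C[C@H]1CC[C@]2(C)C(=O)CCC[C@H]2[C@]1(C)Cc1cc(C(=O)OC)cc(OC)c1OCOC | intermediate
23 | methyl 3-methoxy-4-(methoxymethoxy)-5-{[(1R,2S,4aS,8aS)-1,2,4a-trimethyl-5-methylidenedecahydronaphthalen-1-yl]methyl}benzoate | C=C1CCC[C@H]2[C@](C)(Cc3cc(C(=O)OC)cc(OC)c3OCOC)[C@@H](C)CC[C@]12C | intermediate
24 | polyfibrospongol A, methyl 4-hydroxy-3-methoxy-5-{[(1R,2S,4aS,8aS)-1,2,4a-trimethyl-5-methylidenedecahydronaphthalen-1-yl]methyl}benzoate | C=C1CCC[C@H]2[C@](C)(Cc3cc(C(=O)OC)cc(OC)c3O)[C@@H](C)CC[C@]12C | target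

**Step count**

Total: 16 steps. Longest linear sequence: 13 steps (steps 1–7, then 11–16); the arene branch is steps 8–10.

**Steps most likely to fail**

Step 11. The alkenylpalladium 17 may transmetallate with the boronate before it cyclises, insertion may take place on the wrong face of the isopropenyl group, or 18 may be diverted by 3-exo attack on the C8 methylene before it is arylated. The fallback separates ring closure from arylation and reverses the polarity of the coupling. It sets out from enol triflate 12 and comes back at 19. A domino Heck–borylation of 12 (B2pin2, Pd(PPh3)4, KOAc, 1,4-dioxane, 80 °C) should give 2-{[(1S,4aS,5S,8aS)-5-(tert-butyldimethylsilyloxy)-1,4a-dimethyl-2-methylidenedecahydronaphthalen-1-yl]methyl}-4,4,5,5-tetramethyl-1,3,2-dioxaborolane F1; with acetate as the only base the diboron reagent transmetallates slowly, so cyclisation should come first. A B-alkyl Suzuki coupling of F1 with aryl bromide 15 (Pd(OAc)2, RuPhos, K3PO4, toluene/H2O, 90 °C) then gives 19. If C9 epimers form, they would be separated at the boronate stage.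

Step 1. An alkenyl Grignard reagent on an α-substituted enone may add with low enantioselectivity, or partly in the 1,2 sense. The fallback replaces catalyst control by a classical resolution. It sets out from alcohol 8 of whatever enantiomeric purity step 1 delivers (if need be made with CuBr·SMe2 alone) and comes back at enantiopure 8. Acylation with (1S,4R)-camphanic chloride (pyridine, DMAP, CH2Cl2) gives (1S,2S,3S)-2-methyl-2-[2-(2-methyl-1,3-dioxolan-2-yl)ethyl]-3-(prop-1-en-2-yl)cyclohexyl (1S,4R)-camphanate F2 together with the diastereomer from the minor enantiomer, (1R,2R,3R)-2-methyl-2-[2-(2-methyl-1,3-dioxolan-2-yl)ethyl]-3-(prop-1-en-2-yl)cyclohexyl (1S,4R)-camphanate F3. The two are separated by chromatography or crystallisation, and saponification of F2 (KOH, MeOH/H2O, 60 °C) returns 8.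

Step 12. The exocyclic alkene may migrate into ring B on the metal surface and stall, or hydrogen may be delivered with poor facial selectivity at C8. The fallback changes the control element from kinetic surface delivery to a thermodynamically controlled radical reduction. It sets out from 19 and comes back at 20. Hydrogen-atom-transfer hydrogenation (Mn(dpm)3, PhSiH3, t-BuOOH, i-PrOH, rt) generates the tertiary C8 radical, which should take up hydrogen axially to give the more stable equatorial 8β-methyl isomer; no new compound arises (F0).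

**Further compounds**

F1 | step 11 | 2-{[(1S,4aS,5S,8aS)-5-(tert-butyldimethylsilyloxy)-1,4a-dimethyl-2-methylidenedecahydronaphthalen-1-yl]methyl}-4,4,5,5-tetramethyl-1,3,2-dioxaborolane | C=C1CC[C@]2(C)[C@@H](O[Si](C)(C)C(C)(C)C)CCC[C@H]2[C@]1(C)CB1OC(C)(C)C(C)(C)O1
F2 | step 1 | (1S,2S,3S)-2-methyl-2-[2-(2-methyl-1,3-dioxolan-2-yl)ethyl]-3-(prop-1-en-2-yl)cyclohexyl (1S,4R)-camphanate | C=C(C)[C@@H]1CCC[C@H](OC(=O)[C@@]23CC[C@@](C)(C(=O)O2)C3(C)C)[C@@]1(C)CCC1(C)OCCO1
F3 | step 1 | (1R,2R,3R)-2-methyl-2-[2-(2-methyl-1,3-dioxolan-2-yl)ethyl]-3-(prop-1-en-2-yl)cyclohexyl (1S,4R)-camphanate | C=C(C)[C@H]1CCC[C@@H](OC(=O)[C@@]23CC[C@@](C)(C(=O)O2)C3(C)C)[C@]1(C)CCC1(C)OCCO1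
F0 | step 12 | none | none
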